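The earlier runs and the new flask stem from a simulated flask from invented constants; the scatter is artificial.

Per second was the unit I wanted from Tuesday's run: the next flask hung on whether I could charge less free catalyst.

- Tuesday's: left-handed substrate 1 mM; right-handed substrate 1 mM; gas 0.45 mM (held); free catalyst 0.14 mol%; added ligand 2.3 µM; impurity 0.41 µM; the very flask that is asked about, followed so far
- flask: left-handed substrate 1.0 mM; gas 0.45 mM (held); free catalyst 0.14 mol%; added ligand 2.3 µM; impurity 0.41 µM; right-handed substrate 1.0 mM; time 10 min

- Tuesday's (time / s: left-handed substrate / %, right-handed substrate / %, left-handed product / %): 25.0: 40.2, 50.4, 10.6; 50.0: 30.6, 48.2, 19.5; 80.0: 22.0, 49.2, 27.0; 120: 14.4, 47.5, 36.0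

(readings scatter by 0.5 percentage points)

- free catalyst is single-handed; left-handed substrate and right-handed substrate are mirror images of each other, charged as a racemate, each of them at the stated concentration
- at the start none of the gas is in solution
- an excess is the difference of the two amounts in percent of their sum
- an excess is below zero if the other one leads

- part of the left-handed substrate and right-handed substrate charged together that has reacted at 10 min
- excess of left-handed product over right-handed product in the product at 10 min
- excess of right-handed substrate over left-handed substrate among what is left of the two at 10 min

On Tuesday's run the left-handed substrate fell from 40.2 % to 14.4 %, which I read as a pseudo-first-order decay: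

k = ln(first reading / last reading) / elapsed time = 0.0108 /s

I took each impurity to spend one free catalyst, which the readings cannot test. As fractions of the left-handed substrate charged, the impurity is 0.0410 %, so the working catalyst is:

w = charge − impurity = 0.0990 %

Dividing gives the constant per working catalyst, κ = k/w, the quantity I carried forward:

κ = 10.9 /s

Since w is smaller than the charge, a cut counts for more in w than in the charge, so I left the charge at 0.14 mol%.

The time constant is then:

τ = 1/(κw) = 92.5 s

The time asked is 6.48 time constants. From a starting share of 50.0 %, the left-handed substrate should reach 0.0764 %. I therefore committed to 49.9 % of the charge reacted as left-handed substrate, with c higher by whatever right-handed substrate reacted. Tuesday's right-handed substrate, 50.4 % to 47.5 % against a scatter of 0.5 percentage points, gave me no constant worth committing to.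

The forecast, grounded on “Left-handed substrate decays cleanly first order”, gave c 60.4 %, eP 65 % and eS 99.5 %.

The flask gave c 61.9 %, eP 61.7 % and eS 99.9 %.

    free catalyst + impurity → spent catalyst (k = 1.04 × 10⁷ /M/s)
    free catalyst + left-handed substrate ⇌ catalyst intermediate A (K = 13000 /M, k = 7.05 × 10⁵ /M/s)
    free catalyst + added ligand ⇌ idle complex, settled at all times (K = 5.20 × 10⁵ /M)
    coupling partner + catalyst intermediate B → free catalyst + right-handed product (k = 1110 /M/s)
    gas ⇌ coupling partner, rate k5*(csat - [coupling partner]) (kL = 0.996 /s)
    coupling partner + catalyst intermediate A → free catalyst + left-handed product (k = 59800 /M/s)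
    free catalyst + right-handed substrate ⇌ catalyst intermediate B (K = 15000 /M, k = 6.59 × 10⁵ /M/s)

In this flask impurity stood at 0 % of its charge by 1.00 min, and spent catalyst held at 29.3 % of the catalyst from then to 10.0 min. Left-handed product formed first, half of that step's turnover done by 1.17 min; with left-handed substrate down to 1.18 % at 5.00 min, right-handed product went on from 5.58 % to 11.9 % at 10.0 min. Left-handed substrate ended at 0.00957 %, below my 0.0764 %.

With 0.084 mol% of free catalyst, w becomes 0.0430 %, so κ gives τ = 213 s and left-handed substrate at 2.99 %. That neighbour flask ended with 2.05 % of it, at c 52.8 %, eP 81.8 % and eS 91.3 %.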